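Readings and results are calculated from invented constants; the scatter is artificial.

Square the reagent exposure before forecasting a double product.

| flask | starting material | reagent | remark | time |
|---|---|---|---|---|
| Tuesday's | 0.19 M | 0.17 M | run made earlier |  |
| Saturday's | 0.19 M | 0.33 M | run made earlier |  |
| Sunday's | 0.19 M | 0.42 M | run made earlier |  |
| dawn | 0.19 M | 0.570 M |  | 4.0 h |
| summer | 0.19 M | 0.228 M |  | 4.0 h |

| run | time / h | double product / % | first product / % | starting material / % |
|---|---|---|---|---|
| Tuesday's | 0.250 | 0.1 | 3.1 | 89.6 |
| Tuesday's | 0.667 | 0.3 | 6.9 | 75.8 |
| Tuesday's | 1.33 | 0.3 | 13.1 | 62.7 |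
| Tuesday's | 2.00 | 0 | 15.9 | 54.4 |
| Tuesday's | 3.00 | 0.5 | 17.7 | 46.4 |
| Saturday's | 0.250 | 0.6 | 6.9 | 79.5 |
| Saturday's | 0.667 | 0 | 13.6 | 58.9 |
| Saturday's | 1.33 | 0.5 | 19.9 | 40.3 |
| Saturday's | 2.00 | 0 | 23.8 | 31.6 |
| Saturday's | 3.00 | 2.0 | 27.0 | 23.6 |
| Sunday's | 0.250 | 0.3 | 8.3 | 75.0 |
| Sunday's | 0.417 | 0 | 11.3 | 63.0 |
| Sunday's | 0.833 | 0.8 | 18.4 | 45.1 |
| Sunday's | 1.33 | 0.2 | 23.6 | 31.6 |
| Sunday's | 3.00 | 3.4 | 28.3 | 17.0 |

(standard deviation of a reading: 0.5 percentage points)

- a reading or a percentage of first product counts all its forms, free or not
- a reading of starting material is of its free form alone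

* which of these holds the largest part of the starting material at the end of dawn (double product / first product / other mono adduct / starting material)
* which of these holds the largest part of the starting material at the end of summer (double product / first product / other mono adduct / starting material)
* final double product in dawn, as a percentage of the starting material charged

Minutes of the meeting on dawn and summer. The analyst reported that double product reached 2.0% in Saturday's run and 3.4% in Sunday's run at 3.00 h. The kineticist argued that double product takes up reagent twice in succession, so with c(reagent) frozen at its charge, the pseudo-first-order assumption, it should grow as the square of the exposure c(reagent)·t. He brought each reading to the exposure of Sunday's run by the squared ratio of exposures, and the mean for Saturday's and Sunday's runs gave him 3.32% as the reference yield, meaning the double product reckoned at the exposure of Sunday's run. Tuesday's run gave 3.05%, though its reading is of the size of the scatter. He therefore reckoned 10.9% of double product for dawn and 1.74% for summer.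

The analyst added that Tuesday's run ended with free starting material at 46.4%, more than the shortfall of 35.4%. Sunday's run ended with a shortfall of 51.3%, more than its first product. The chair noted that a reading of starting material counts its free form alone. The meeting named other mono adduct for dawn and starting material for summer, whose charge lies nearer Tuesday's than Saturday's.

The forecast named other mono adduct for dawn, other mono adduct for summer and 8% of double product, holding that “the unseen other mono adduct is the main product”.

Dawn ends with 8.70% of double product and other mono adduct largest at 38.3%. Summer ends with starting material largest at 30.7%, ahead of other mono adduct at 26.4%. In dawn at 4.00 h, reagent stands at 36.1% of its charge, and the reckoned 10.9% lies above the result. In summer, the reference yield gave 1.74% against 1.13%, again too high.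

    starting material + first product ⇌ idle adduct, settled at all times (K = 54.0 M⁻¹)
    starting material + reagent → other mono adduct + by-product (k = 1.10 M⁻¹ h⁻¹)
    reagent + other mono adduct → double product + by-product (k = 0.0690 M⁻¹ h⁻¹)
    reagent ⇌ dormant form (K = 1.10, k = 0.290 h⁻¹)
    starting material + reagent → first product + by-product (k = 1.00 M⁻¹ h⁻¹)
    reagent + first product → double product + by-product (k = 0.610 M⁻¹ h⁻¹)

For a neighbour of dawn charged with 0.14 M of reagent, the reference yield gives 0.656% of double product. The computed result is 0.377%, lower again.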